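**Plan** (longipinane numbering: C1 ketone, C2 CH2, C3 CH–CH3, cyclobutane C4–C5–C11–C10, C6 quaternary carrying C15H2–O, C7 and C8 CH–O, C9 CH2)
1. Cuts: first the three angelate C–O bonds, then C3–C4 of the six-membered ring. C4 and C11 are the 1,3-related carbons of the cyclobutane and are spanned by the C1–C2–C3 bridge, so both can be bridgeheads of a bicyclo[1.1.0]butane (wing carbons C5 and C10, already tied by the seven-membered ring) whose central C4–C11 bond is exchanged for C3–C4 by a C3 radical on a but-3-enoyl group at C11.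
2. Further cuts: C11–C4 and C11–C10 (carbene of a C5 diazoacetate onto C4=C10), C4=C10 (metathesis), C5–C6 (allylic alkylation), C6–CH3, C6–C7 (Dieckmann), C8–C9 (glyoxylate ene).
3. Forward ring order: tetronic acid ring (C15, C6, C7, C8, O), opened to an acyclic triol, then the seven-membered ring, then the bicyclobutane, then the six-membered ring in the key step.
4. Stereochemistry: C8 from the (S)-BINOL–titanium ene catalyst; C5 from the iridium catalyst; C6 and C7 from the tetronic ring (methyl iodide and hydride both add anti to the resident groups); C4, C10 and C11 follow from C5 through the tricyclic frame; C3 is set in the key step.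

Key step: step 16

Assumption: the iridium–phosphoramidite catalyst follows the usual facial model of its family; the ligand enantiomer used is the one that gives the 3R adduct 9.

**Step 1**
Reactants: 1 methyl glyoxylate; 2 isobutene
Product: 3 methyl (2S)-2-hydroxy-4-methylpent-4-enoate
Conditions: (S)-BINOL (10 mol %), Ti(OiPr)2Cl2 (10 mol %), 4 Å MS, CH2Cl2, −30 °C
Reagents that add atoms: none
Why: Asymmetric glyoxylate–ene reaction (Mikami), in which the chiral titanium–BINOL Lewis acid binds the aldehyde and isobutene delivers an allylic hydrogen through a six-membered transition state, the (S)-ligand setting C8 as S.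

**Step 2**
Reactants: 3 methyl (2S)-2-hydroxy-4-methylpent-4-enoate
Product: 4 methyl (2S)-2-acetoxy-4-methylpent-4-enoate
Conditions: Ac2O, pyridine, DMAP (cat.), CH2Cl2, 0 °C → rt
Reagents that add atoms: acetic anhydride CC(=O)OC(C)=O
Why: DMAP-catalysed O-acylation that brings in C15 and C6 and does not touch the carbinol stereocentre.

**Step 3**
Reactants: 4 methyl (2S)-2-acetoxy-4-methylpent-4-enoate
Product: 5 (5S)-4-hydroxy-5-(2-methylprop-2-en-1-yl)furan-2(5H)-one
Conditions: LiN(SiMe3)2 (2.2 equiv), THF, −78 → 0 °C; then 1 M HCl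
Reagents that add atoms: none
Why: Dieckmann condensation of an α-acyloxy ester (the acetate enolate closes onto the methyl ester, 5-exo-trig), the standard route to 5-substituted tetronic acids, run cold so that C8 is not deprotonated.

**Step 4**
Reactants: 6 tert-butyl but-3-enoate; 7 allyl methyl carbonate (4 equiv)
Product: 8 tert-butyl (3E)-5-[(methoxycarbonyl)oxy]pent-3-enoate
Conditions: second-generation Grubbs catalyst RuCl2(H2IMes)(PCy3)(=CHPh) (3 mol %), CH2Cl2, 40 °C
Reagents that add atoms: none
Why: Olefin cross-metathesis of two terminal alkenes, driven to the heterodimer by excess of the cheap carbonate and giving mainly the thermodynamically preferred E alkene.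

**Step 5**
Reactants: 5 (5S)-4-hydroxy-5-(2-methylprop-2-en-1-yl)furan-2(5H)-one; 8 tert-butyl (3E)-5-[(methoxycarbonyl)oxy]pent-3-enoate
Product: 9 tert-butyl (3R)-3-[(5S)-4-hydroxy-5-(2-methylprop-2-en-1-yl)-2-oxo-2,5-dihydrofuran-3-yl]pent-4-enoate
Conditions: [Ir(cod)Cl]2 (2 mol %), one enantiomer of the BINOL-derived N,N-bis(1-phenylethyl)phosphoramidite (4 mol %), TBD (10 mol %, catalyst activated first), THF, 25 °C
Reagents that add atoms: none
Why: Iridium-catalysed asymmetric allylic alkylation, in which the tetronate (formed by the methoxide that the carbonate releases) attacks the substituted terminus of the allyl–iridium complex to give the branched product, the ligand fixing C5 as R while C6 stays an enol carbon.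

**Step 6**
Reactants: 9 tert-butyl (3R)-3-[(5S)-4-hydroxy-5-(2-methylprop-2-en-1-yl)-2-oxo-2,5-dihydrofuran-3-yl]pent-4-enoate
Product: 10 tert-butyl (3R)-3-[(3R,5S)-3-methyl-5-(2-methylprop-2-en-1-yl)-2,4-dioxooxolan-3-yl]pent-4-enoate
Conditions: MeI (5 equiv), K2CO3 (1.5 equiv), acetone, 25 °C
Reagents that add atoms: iodomethane CI
Why: C-alkylation of a 3-substituted tetronate by a soft electrophile; the methyl should enter the planar enolate anti to the C8 methallyl group, which places the C5 branch cis to it and sets C6.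

**Step 7**
Reactants: 10 tert-butyl (3R)-3-[(3R,5S)-3-methyl-5-(2-methylprop-2-en-1-yl)-2,4-dioxooxolan-3-yl]pent-4-enoate
Product: 12 tert-butyl (3R,4S,5S,6S)-3-ethenyl-5,6-dihydroxy-4-(hydroxymethyl)-4,8-dimethylnon-8-enoate, via hydroxy lactone 11 (not isolated)
Conditions: LiBH4 (4 equiv), THF–MeOH (20:1), −40 → 25 °C; aq. NH4Cl
Reagents that add atoms: none
Why: Borohydride reduction in which hydride should attack the C7 ketone from the face of the small C6 methyl and C8–H (anti to the C5 branch and the methallyl group), setting C7, after which the γ-lactone is reduced to the C15/C8 diol while the hindered tert-butyl ester is left.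

**Step 8**
Reactants: 12 tert-butyl (3R,4S,5S,6S)-3-ethenyl-5,6-dihydroxy-4-(hydroxymethyl)-4,8-dimethylnon-8-enoate
Product: 13 tert-butyl (3R,4S,5S,6S)-5,6-bis(tert-butyldimethylsilyloxy)-4-[(tert-butyldimethylsilyloxy)methyl]-3-ethenyl-4,8-dimethylnon-8-enoate
Conditions: TBSOTf (3.6 equiv), 2,6-lutidine (6 equiv), CH2Cl2, −78 → 0 °C
Reagents that add atoms: tert-butyldimethylsilyl triflate CC(C)(C)[Si](C)(C)OS(=O)(=O)C(F)(F)F
Why: Silyl triflate silylation, fast enough for the hindered C7 hydroxyl at low temperature, where the tert-butyl ester is not yet cleaved.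

**Step 9**
Reactants: 13 tert-butyl (3R,4S,5S,6S)-5,6-bis(tert-butyldimethylsilyloxy)-4-[(tert-butyldimethylsilyloxy)methyl]-3-ethenyl-4,8-dimethylnon-8-enoate
Product: 14 tert-butyl 2-[(1R,5S,6S,7S)-5,6-bis(tert-butyldimethylsilyloxy)-7-[(tert-butyldimethylsilyloxy)methyl]-3,7-dimethylcyclohept-2-en-1-yl]acetate
Conditions: second-generation Grubbs catalyst RuCl2(H2IMes)(PCy3)(=CHPh) (10 mol %), toluene (0.005 M), 80 °C
Reagents that add atoms: none
Why: Ring-closing metathesis that starts at the monosubstituted vinyl group and closes onto the isopropenyl group to give the trisubstituted C4=C10 cycloheptene, with no stereocentre involved.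

**Step 10**
Reactants: 14 tert-butyl 2-[(1R,5S,6S,7S)-5,6-bis(tert-butyldimethylsilyloxy)-7-[(tert-butyldimethylsilyloxy)methyl]-3,7-dimethylcyclohept-2-en-1-yl]acetate
Product: 16 tert-butyl 2-diazo-2-[(1R,5S,6S,7S)-5,6-bis(tert-butyldimethylsilyloxy)-7-[(tert-butyldimethylsilyloxy)methyl]-3,7-dimethylcyclohept-2-en-1-yl]acetate, via trifluoroacetyl ester 15 (not isolated)
Conditions: LiN(iPr)2 (1.2 equiv), THF, −78 °C; CF3CO2CH2CF3 (1.5 equiv); aq. HCl work-up; then MsN3 (1.5 equiv), Et3N (2 equiv), H2O (1 equiv), MeCN, 25 °C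
Reagents that add atoms: methanesulfonyl azide CS(=O)(=O)N=[N+]=[N-]; 2,2,2-trifluoroethyl trifluoroacetate O=C(OCC(F)(F)F)C(F)(F)F (its atoms stay in 15 only)
Why: Detrifluoroacetylative diazo transfer (Danheiser), in which Claisen acylation of the only enolisable position, C11, activates it for diazo transfer and the trifluoroacetyl group then leaves.

**Step 11**
Reactants: 16 tert-butyl 2-diazo-2-[(1R,5S,6S,7S)-5,6-bis(tert-butyldimethylsilyloxy)-7-[(tert-butyldimethylsilyloxy)methyl]-3,7-dimethylcyclohept-2-en-1-yl]acetate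
Product: 17 tert-butyl 4,5-bis(tert-butyldimethylsilyloxy)-6-[(tert-butyldimethylsilyloxy)methyl]-2,6-dimethyltricyclo[5.1.0.0(2,8)]octane-1-carboxylate (bicyclobutane: central bond C4–C11, wings C5 and C10, C5–H and C10–CH3 exo; C6, C7, C8 as in 14)
Conditions: Rh2(O2CCPh3)4 (1 mol %), CH2Cl2, −78 → 0 °C, slow addition of 16
Reagents that add atoms: none
Why: Intramolecular cyclopropanation of an α-allyl α-diazo ester by a rhodium carbenoid (bicyclobutanation), in which C11 can reach C4=C10 only on the face on which it sits at C5, so C4, C10 and C11 follow from C5, and the bulky carboxylate ligand at low temperature should hold back the 1,2-hydride shift from C5.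

**Step 12**
Reactants: 17 bicyclobutane tert-butyl ester
Product: 18 bicyclobutylmethanol (C11–CH2OH in place of the ester of 17)
Conditions: iBu2AlH (3 equiv), CH2Cl2, −78 → 0 °C; Rochelle salt
Reagents that add atoms: none
Why: Aluminium hydride reduction of the ester to the primary alcohol, known to leave bicyclobutane carboxylates intact.

**Step 13**
Reactants: 18 bicyclobutylmethanol
Product: 19 bicyclobutane carbaldehyde (C11–CHO)
Conditions: Dess–Martin periodinane (1.5 equiv), NaHCO3, CH2Cl2, 0 °C
Reagents that add atoms: none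
Why: Buffered Dess–Martin oxidation, neutral enough for the acid-sensitive bicyclobutane.

**Step 14**
Reactants: 19 bicyclobutane carbaldehyde; 20 allylmagnesium bromide
Product: 21 homoallylic alcohol (C11–CH(OH)CH2CH=CH2, both C1 epimers)
Conditions: 20 (1.5 equiv), Et2O, −78 °C; aq. NH4Cl
Reagents that add atoms: none
Why: Grignard 1,2-addition to the aldehyde, which brings in C2, C3 and the future C3 methyl; the carbinol configuration is removed in the next step.

**Step 15**
Reactants: 21 homoallylic alcohol
Product: 22 tricyclic but-3-enoyl bicyclo[1.1.0]butane (C11–C(=O)CH2CH=CH2; the key-step precursor)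
Conditions: Dess–Martin periodinane (1.5 equiv), NaHCO3, CH2Cl2, 0 °C
Reagents that add atoms: none
Why: Buffered Dess–Martin oxidation of a homoallylic alcohol, which gives the β,γ-unsaturated ketone without moving the alkene into conjugation.

**Step 16**
Reactants: 22 tricyclic but-3-enoyl bicyclo[1.1.0]butane
Product: 23 7,8,15-tris-O-(tert-butyldimethylsilyl)longipinan-1-one (complete carbon skeleton; C3 methyl on the C5 side)
Conditions: Fe(acac)3 (30 mol %), PhSiH3 (2.5 equiv), EtOH–THF (1:1), 0.01 M, 40 °C
Reagents that add atoms: none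
Why: Proposed new method: an iron hydride formed from Fe(acac)3 and PhSiH3 should transfer a hydrogen atom to the terminal CH2 of the but-3-enoyl group, and the secondary C3 radical, held over the convex face by the C2–C1 tether, should attack bridgehead C4 as the bent, p-rich C4–C11 bond breaks; the C11 radical is alpha to the C1 ketone, is reduced by divalent iron to the enolate and protonated by ethanol. The closest known reactions are intermolecular radical additions to acyl bicyclo[1.1.0]butanes (strain-release Giese additions) and hydrogen-atom-transfer-initiated Giese cyclizations onto enones; an intramolecular attack on the convex face through a three-atom tether has not been shown. The six-membered ring C1–C2–C3–C4–C5–C11 closes in a mode that is 5-endo with respect to the C11–C4 bond being broken, which the length of that bond and the release of bicyclobutane strain should make feasible. Of the three new stereocentres, C4 and C11 are dictated by the tricyclic frame (the tether reaches only the convex face, and C11 can take its hydrogen only from outside the new bridge), while C3 is set in the transition state, its methyl turning towards C5–H and away from the C10 methyl that overhangs the forming ring. The step needs hydrogen-atom transfer to the single terminal alkene and ring closure faster than reduction of the C3 radical, which the absence of any other alkene and the proximity enforced by the acyl tether should secure.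

**Step 17**
Reactants: 23 7,8,15-tris-O-(tert-butyldimethylsilyl)longipinan-1-one
Product: 24 7,8,15-trihydroxylongipinan-1-one
Conditions: HF·pyridine, pyridine, THF, 0 → 25 °C
Reagents that add atoms: none
Why: Fluoride-driven cleavage of the three silyl ethers under buffered conditions that should leave the ketone and the cyclobutane untouched.

**Step 18**
Reactants: 24 7,8,15-trihydroxylongipinan-1-one; 25 angelic acid
Product: 27 CNP0214984.1 (7,8,15-tri-O-angeloyl-longipinan-1-one), via mixed anhydride 26 (not isolated)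
Conditions: 25 (6 equiv), 2,4,6-trichlorobenzoyl chloride (6 equiv), Et3N (12 equiv), toluene, 25 °C; then 24, toluene, 80 °C
Reagents that add atoms: 2,4,6-trichlorobenzoyl chloride O=C(Cl)c1c(Cl)cc(Cl)cc1Cl (its atoms stay in 26 only)
Why: Yamaguchi esterification through the mixed anhydride, attacked at the less hindered angeloyl carbonyl; leaving out DMAP and using a non-polar solvent should keep the Z alkene from isomerising to the tiglate.

**Compound list**
1 | methyl glyoxylate | COC(=O)C=O | starting material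
2 | isobutene | CC(C)=C | starting material
3 | methyl (2S)-2-hydroxy-4-methylpent-4-enoate | COC(=O)[C@@H](O)CC(C)=C | intermediate
4 | methyl (2S)-2-acetoxy-4-methylpent-4-enoate | COC(=O)[C@@H](OC(C)=O)CC(C)=C | intermediate
5 | (5S)-4-hydroxy-5-(2-methylprop-2-en-1-yl)furan-2(5H)-one | OC1=CC(=O)O[C@H]1CC(C)=C | intermediate
6 | tert-butyl but-3-enoate | C=CCC(=O)OC(C)(C)C | starting material
7 | allyl methyl carbonate | C=CCOC(=O)OC | starting material
8 | tert-butyl (3E)-5-[(methoxycarbonyl)oxy]pent-3-enoate | COC(=O)OC/C=C/CC(=O)OC(C)(C)C | intermediate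
9 | tert-butyl (3R)-3-[(5S)-4-hydroxy-5-(2-methylprop-2-en-1-yl)-2-oxo-2,5-dihydrofuran-3-yl]pent-4-enoate | CC(C)(C)OC(=O)C[C@H](C=C)C1=C(O)[C@H](CC(C)=C)OC1=O | intermediate
10 | tert-butyl (3R)-3-[(3R,5S)-3-methyl-5-(2-methylprop-2-en-1-yl)-2,4-dioxooxolan-3-yl]pent-4-enoate | CC(C)(C)OC(=O)C[C@H](C=C)[C@]1(C)C(=O)[C@H](CC(C)=C)OC1=O | intermediate
11 | tert-butyl (3R)-3-[(3R,4S,5S)-4-hydroxy-3-methyl-5-(2-methylprop-2-en-1-yl)-2-oxooxolan-3-yl]pent-4-enoate | CC(C)(C)OC(=O)C[C@H](C=C)[C@]1(C)[C@H](O)[C@H](CC(C)=C)OC1=O | intermediate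
12 | tert-butyl (3R,4S,5S,6S)-3-ethenyl-5,6-dihydroxy-4-(hydroxymethyl)-4,8-dimethylnon-8-enoate | C=C[C@@H](CC(=O)OC(C)(C)C)[C@@](C)(CO)[C@H](O)[C@@H](O)CC(C)=C | intermediate
13 | tris-TBS ether of 12 | C=C[C@@H](CC(=O)OC(C)(C)C)[C@@](C)(CO[Si](C)(C)C(C)(C)C)[C@H](O[Si](C)(C)C(C)(C)C)[C@@H](O[Si](C)(C)C(C)(C)C)CC(C)=C | intermediate
14 | tert-butyl 2-[(1R,5S,6S,7S)-5,6-bis(TBSO)-7-(TBSOCH2)-3,7-dimethylcyclohept-2-en-1-yl]acetate | CC(C)(C)[Si](C)(C)OC[C@]1(C)[C@H](CC(=O)OC(C)(C)C)C=C(C)C[C@H](O[Si](C)(C)C(C)(C)C)[C@H]1O[Si](C)(C)C(C)(C)C | intermediate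
15 | α-trifluoroacetyl derivative of 14 (C11 epimers) | CC(C)(C)[Si](C)(C)OC[C@]1(C)[C@H](C(C(=O)C(F)(F)F)C(=O)OC(C)(C)C)C=C(C)C[C@H](O[Si](C)(C)C(C)(C)C)[C@H]1O[Si](C)(C)C(C)(C)C | intermediate
16 | α-diazo ester of 14 | CC(C)(C)[Si](C)(C)OC[C@]1(C)[C@H](C(=[N+]=[N-])C(=O)OC(C)(C)C)C=C(C)C[C@H](O[Si](C)(C)C(C)(C)C)[C@H]1O[Si](C)(C)C(C)(C)C | intermediate
17 | tricyclic bicyclobutane tert-butyl ester | CC(C)(C)[Si](C)(C)OC[C@]1(C)[C@H]2[C@@H]3[C@@]2(C(=O)OC(C)(C)C)[C@]3(C)C[C@H](O[Si](C)(C)C(C)(C)C)[C@H]1O[Si](C)(C)C(C)(C)C | intermediate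
18 | bicyclobutylmethanol | CC(C)(C)[Si](C)(C)OC[C@]1(C)[C@H]2[C@@H]3[C@@]2(CO)[C@]3(C)C[C@H](O[Si](C)(C)C(C)(C)C)[C@H]1O[Si](C)(C)C(C)(C)C | intermediate
19 | bicyclobutane carbaldehyde | CC(C)(C)[Si](C)(C)OC[C@]1(C)[C@H]2[C@@H]3[C@@]2(C=O)[C@]3(C)C[C@H](O[Si](C)(C)C(C)(C)C)[C@H]1O[Si](C)(C)C(C)(C)C | intermediate
20 | allylmagnesium bromide | C=CC[Mg]Br | starting material
21 | homoallylic alcohol (C1 epimers) | CC(C)(C)[Si](C)(C)OC[C@]1(C)[C@H]2[C@@H]3[C@@]2(C(O)CC=C)[C@]3(C)C[C@H](O[Si](C)(C)C(C)(C)C)[C@H]1O[Si](C)(C)C(C)(C)C | intermediate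
22 | tricyclic but-3-enoyl bicyclo[1.1.0]butane | CC(C)(C)[Si](C)(C)OC[C@]1(C)[C@H]2[C@@H]3[C@@]2(C(=O)CC=C)[C@]3(C)C[C@H](O[Si](C)(C)C(C)(C)C)[C@H]1O[Si](C)(C)C(C)(C)C | intermediate
23 | 7,8,15-tris-O-TBS-longipinan-1-one | CC(C)(C)[Si](C)(C)OC[C@]1(C)[C@H]2[C@@H]3[C@H](C)CC(=O)[C@H]2[C@]3(C)C[C@H](O[Si](C)(C)C(C)(C)C)[C@H]1O[Si](C)(C)C(C)(C)C | intermediate
24 | 7,8,15-trihydroxylongipinan-1-one (7-O cis to the C6 methyl, trans to 8-O) | OC[C@]1(C)[C@H]2[C@@H]3[C@H](C)CC(=O)[C@H]2[C@]3(C)C[C@H](O)[C@H]1O | intermediate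
25 | angelic acid | C/C=C(/C)C(=O)O | starting material
26 | angelic 2,4,6-trichlorobenzoic anhydride | C/C=C(/C)C(=O)OC(=O)c1c(Cl)cc(Cl)cc1Cl | intermediate
27 | CNP0214984.1 | C/C=C(/C)C(=O)OC[C@]1(C)[C@H]2[C@@H]3[C@H](C)CC(=O)[C@H]2[C@]3(C)C[C@H](OC(=O)/C(C)=C\C)[C@H]1OC(=O)/C(C)=C\C | target

**Count:** 18 steps in total; longest linear sequence 17 steps (steps 1–3 and 5–18).

**Steps most likely to fail**

1. Step 16. The C3 radical may be reduced, or the acyl bicyclobutane may be opened by the alcohol, before the tether-enforced attack on C4 takes place. The fallback uses known reactions and sets out from ketone 22. Hydroiodination across the central bond (NaI, AcOH, THF, 0 °C; iodide to C4, proton to C11) gives the cyclobutyl iodide F1, whose C11 acyl group can equilibrate through the enol to the face away from the C6–C9 bridge. Bu3SnH with AIBN (slow addition, benzene, 80 °C) then forms the planar C4 cyclobutyl radical, which closes 6-exo-trig onto C3 of the terminal alkene; hydrogen transfer to the primary radical makes the C3 methyl. The route is rejoined at 23.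

2. Step 11. A 1,2-hydride shift from C5 to the carbenoid carbon, or poor folding of the silyl-laden ring, may outrun capture by the trisubstituted alkene. The fallback moves ring closure and carbene transfer onto the lactone-bridged scaffold and sets out from dione 10. NaBH4 (MeOH, −40 °C) stops at hydroxy lactone 11, and TBSOTf gives the silyl ether F2. Ring-closing metathesis on the γ-lactone, which holds the two alkene arms cis, gives the bridged cycloheptene lactone F3. Trifluoroacetylation to the keto ester F4 and diazo transfer give the diazo ester F5, and Rh2(O2CCPh3)4 gives the lactone-bridged bicyclobutane F6. LiBH4 opens the lactone to the diol F7, and TBSOTf returns to 17.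

3. Step 5. The tetronate may be allylated on oxygen or at the unsubstituted terminus, or the carbonate may eliminate to a dienoate. The fallback replaces the metal-catalysed substitution by a sigmatropic shift and sets out from 8 and 5. Methanolysis of carbonate 8 (K2CO3, MeOH) gives the allylic alcohol F8. Mitsunobu etherification of tetronic acid 5 (PPh3, DIAD) gives the 4-O-allyl tetronate F9. Heating (toluene, 110 °C) brings about a Claisen rearrangement through a chair transition state on the ring face anti to the methallyl group, which should give C5 as R. The route is rejoined at 9.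

**Further compounds**
F1 | step 16 | cyclobutyl iodide (iodide at C4 on the bridge side, but-3-enoyl at C11 on the opposite face) | CC(C)(C)[Si](C)(C)OC[C@]1(C)[C@H]2[C@@H](I)[C@@](C)(C[C@H](O[Si](C)(C)C(C)(C)C)[C@H]1O[Si](C)(C)C(C)(C)C)[C@@H]2C(=O)CC=C
F2 | step 11 | 4-O-TBS ether of hydroxy lactone 11 | CC(C)(C)OC(=O)C[C@H](C=C)[C@]1(C)[C@H](O[Si](C)(C)C(C)(C)C)[C@H](CC(C)=C)OC1=O
F3 | step 11 | bridged cycloheptene γ-lactone (C15(=O)–O–C8 bridge, C7–OTBS) | CC(C)(C)OC(=O)C[C@@H]1C=C(C)C[C@@H]2OC(=O)[C@@]1(C)[C@@H]2O[Si](C)(C)C(C)(C)C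
F4 | step 11 | α-trifluoroacetyl derivative of F3 (C11 epimers) | CC(C)(C)OC(=O)C(C(=O)C(F)(F)F)[C@@H]1C=C(C)C[C@@H]2OC(=O)[C@@]1(C)[C@@H]2O[Si](C)(C)C(C)(C)C
F5 | step 11 | α-diazo ester of F3 | CC(C)(C)OC(=O)C(=[N+]=[N-])[C@@H]1C=C(C)C[C@@H]2OC(=O)[C@@]1(C)[C@@H]2O[Si](C)(C)C(C)(C)C
F6 | step 11 | lactone-bridged bicyclobutane tert-butyl ester | O=C1[C@]2(C)[C@H]3[C@@H]4[C@@]3(C(=O)OC(C)(C)C)[C@]4(C)C[C@H](O1)[C@H]2O[Si](C)(C)C(C)(C)C
F7 | step 11 | bicyclobutane ester with free C15 and C8 hydroxyls | OC[C@]1(C)[C@H]2[C@@H]3[C@@]2(C(=O)OC(C)(C)C)[C@]3(C)C[C@H](O)[C@H]1O[Si](C)(C)C(C)(C)C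
F8 | step 5 | tert-butyl (3E)-5-hydroxypent-3-enoate | OC/C=C/CC(=O)OC(C)(C)C
F9 | step 5 | (5S)-4-O-[(2E)-4-(tert-butoxycarbonyl)but-2-enyl] tetronate of 5 | CC(C)(C)OC(=O)C/C=C/COC1=CC(=O)O[C@H]1CC(C)=C
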